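**Retrosynthetic overview**

1. Target 22 comes from isopropenyl diester 20 by SeO2 oxidation of the allylic CH3 (last step); 20 comes from two separate acylations, the C3–OH first and the side-chain OH after desilylation.
2. The isopropenyl group comes from the C2-ethynyl group of 15 by Zr-catalysed methylalumination.
3. Key step: 15 comes from 13 by intramolecular [4+2] addition of the tethered alkyne across C3/C6 of a 3-alkoxypyridazine, then loss of N2. This closes the dihydrofuran and creates the benzene ring in one operation.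
4. 13 comes from SNAr of C2-symmetric (3R,4R)-hexa-1,5-diyne-3,4-diol 12 (from D-tartrate; becomes C2/C3) on chloropyridazine 8 (from L-lactic acid; carries the side-chain carbinol).
5. Ring order: pyridazine (sacrificial diene, steps 2–5), then dihydrofuran and benzene together (step 9).

Assumption: 1, 2 and 9 are bought as such (1 is made from L-lactic acid, 9 from D-tartaric acid). TBDPS = tert-butyldiphenylsilyl. The route is a design from known reaction types and has not been run.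

**Route**

Step 1
Reactants: 1 (2S)-2-(acetyloxy)propanoyl chloride; 2 ethyl 3-iodopropanoate
Product: 4 ethyl (5S)-5-(acetyloxy)-4-oxohexanoate, via organozinc iodide 3 (not isolated)
Conditions: 2, Zn dust, LiCl, THF, 40 °C; then 1, Pd(PPh3)4 (3 mol %), THF, 0 °C → rt
Reagents that add atoms: none
Why: Negishi acylation with a non-basic zinc homoenolate gives the γ-keto ester without enolising the lactate-derived centre, which is bought in 1.

Step 2
Reactants: 4 ethyl (5S)-5-(acetyloxy)-4-oxohexanoate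
Product: 5 6-[(1S)-1-hydroxyethyl]-4,5-dihydropyridazin-3(2H)-one
Conditions: N2H4·H2O (1.2 equiv), EtOH, 0 °C → rt; then N2H4·H2O (3 equiv), 60 °C
Reagents that add atoms: hydrazine, NN
Why: Hydrazone formation at the ketone and lactamisation onto the ester (cyclocondensation of a γ-keto ester) close the diazine ring in the cold, and the excess hydrazine then cleaves the acetate; the carbinol centre is not involved.

Step 3
Reactants: 5 6-[(1S)-1-hydroxyethyl]-4,5-dihydropyridazin-3(2H)-one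
Product: 6 6-[(1S)-1-(TBDPSO)ethyl]-4,5-dihydropyridazin-3(2H)-one
Conditions: TBDPSCl, imidazole, DMF, rt
Reagents that add atoms: tert-butyl(chloro)diphenylsilane, CC(C)(C)[Si](Cl)(c1ccccc1)c1ccccc1
Why: Standard O-silylation of the secondary alcohol; the acid- and heat-stable TBDPS ether is chosen to survive CuCl2/HCl, POCl3, NaH and the 230 °C cycloaddition.

Step 4
Reactants: 6 6-[(1S)-1-(TBDPSO)ethyl]-4,5-dihydropyridazin-3(2H)-one
Product: 7 6-[(1S)-1-(TBDPSO)ethyl]pyridazin-3(2H)-one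
Conditions: CuCl2 (2.2 equiv), MeCN, reflux
Reagents that add atoms: none
Why: Cu(II)-mediated dehydrogenation (α-chlorination then dehydrochlorination) aromatises the ring through the endocyclic ene-hydrazine, so the exocyclic stereocentre is not enolised.

Step 5
Reactants: 7 6-[(1S)-1-(TBDPSO)ethyl]pyridazin-3(2H)-one
Product: 8 3-chloro-6-[(1S)-1-(TBDPSO)ethyl]pyridazine
Conditions: POCl3 (3 equiv), i-Pr2NEt, MeCN, 80 °C
Reagents that add atoms: phosphoryl chloride, O=P(Cl)(Cl)Cl
Why: Deoxychlorination of the lactam (O-phosphorylation, then chloride addition–elimination) gives the SNAr-active 3-chlorodiazine; the base buffers HCl to keep the silyl ether.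

Step 6
Reactants: 9 dimethyl (4S,5S)-2,2-dimethyl-1,3-dioxolane-4,5-dicarboxylate
Product: 11 (4R,5R)-4,5-diethynyl-2,2-dimethyl-1,3-dioxolane, via dialdehyde 10 (not isolated)
Conditions: DIBAL-H (2.2 equiv), CH2Cl2, −78 °C; then MeOH, K2CO3, Bestmann–Ohira reagent (2.5 equiv), −78 °C → rt
Reagents that add atoms: dimethyl (1-diazo-2-oxopropyl)phosphonate, CC(=O)C(=[N+]=[N-])P(=O)(OC)OC
Why: DIBAL reduction stops at the aluminium hemiacetals and the released dialdehyde is homologated in the same pot (Seyferth–Gilbert/Ohira–Bestmann alkynylation); both D-tartrate centres are kept because the trans-dioxolane is the favoured arrangement (the descriptor changes from S to R only through CIP priorities).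

Step 7
Reactants: 11 (4R,5R)-4,5-diethynyl-2,2-dimethyl-1,3-dioxolane
Product: 12 (3R,4R)-hexa-1,5-diyne-3,4-diol
Conditions: 2 M aq. HCl, THF, 40 °C
Reagents that add atoms: none
Why: Acid-catalysed acetal hydrolysis frees the C2-symmetric threo diol without touching the C–O stereocentres.

Step 8
Reactants: 8 3-chloro-6-[(1S)-1-(TBDPSO)ethyl]pyridazine; 12 (3R,4R)-hexa-1,5-diyne-3,4-diol
Product: 13 (3R,4R)-4-({6-[(1S)-1-(TBDPSO)ethyl]pyridazin-3-yl}oxy)hexa-1,5-diyn-3-ol
Conditions: 12 (2 equiv), NaH (1.1 equiv), DMF, 0 °C; then 8, 0 → 60 °C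
Reagents that add atoms: none
Why: SNAr (addition–elimination) of the mono-alkoxide at C3 of the chlorodiazine; the two hydroxyls of 12 are homotopic, so only one mono-ether can form, and both C–O bonds at the stereocentres stay intact.

Step 9
Reactants: 13 (3R,4R)-4-({6-[(1S)-1-(TBDPSO)ethyl]pyridazin-3-yl}oxy)hexa-1,5-diyn-3-ol
Product: 15 (2R,3R)-2-ethynyl-5-[(1S)-1-(TBDPSO)ethyl]-2,3-dihydro-1-benzofuran-3-ol, via bridged diazabicyclooctatriene 14 (not isolated)
Conditions: 1,3,5-triisopropylbenzene (0.01 M), 230 °C, Ar, sealed tube, 18 h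
Reagents that add atoms: none
Why: Intramolecular inverse-electron-demand Diels–Alder reaction of the alkyne across C3/C6 of the 1,2-diazine, then retro-Diels–Alder loss of N2, forms the dihydrofuran and the benzene ring with the tether fixing the regiochemistry (side chain at C5); no stereocentre is made or broken, and the threo tether carbons become the cis C2/C3 pair.

Step 10
Reactants: 15 (2R,3R)-2-ethynyl-5-[(1S)-1-(TBDPSO)ethyl]-2,3-dihydro-1-benzofuran-3-ol
Product: 17 (2R,3R)-2-(prop-1-en-2-yl)-5-[(1S)-1-(TBDPSO)ethyl]-2,3-dihydro-1-benzofuran-3-ol, via alkenylalane 16 (not isolated)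
Conditions: AlMe3 (4 equiv), Cp2ZrCl2 (0.3 equiv), CH2Cl2, 0 °C → rt; then aq. Rochelle salt, 0 °C
Reagents that add atoms: trimethylaluminium, C[Al](C)C
Why: Negishi Zr-catalysed carboalumination adds methyl to the internal and aluminium to the terminal alkyne carbon (syn), so protonolysis gives the isopropenyl group; the hydroxyl is carried as its aluminium alkoxide and C2/C3 are unchanged.

Step 11
Reactants: 17 (2R,3R)-2-(prop-1-en-2-yl)-5-[(1S)-1-(TBDPSO)ethyl]-2,3-dihydro-1-benzofuran-3-ol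
Product: 18 (2R,3R)-2-(prop-1-en-2-yl)-5-[(1S)-1-(TBDPSO)ethyl]-2,3-dihydro-1-benzofuran-3-yl 3-methylbutanoate
Conditions: isovaleryl chloride, pyridine, DMAP (cat.), CH2Cl2, 0 °C → rt
Reagents that add atoms: 3-methylbutanoyl chloride, CC(C)CC(Cl)=O
Why: DMAP-catalysed O-acylation of the only free hydroxyl, with retention at C3.

Step 12
Reactants: 18 (2R,3R)-2-(prop-1-en-2-yl)-5-[(1S)-1-(TBDPSO)ethyl]-2,3-dihydro-1-benzofuran-3-yl 3-methylbutanoate
Product: 19 (2R,3R)-5-[(1S)-1-hydroxyethyl]-2-(prop-1-en-2-yl)-2,3-dihydro-1-benzofuran-3-yl 3-methylbutanoate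
Conditions: TBAF, AcOH (1:1), THF, rt → 40 °C
Reagents that add atoms: none
Why: Fluoride-driven Si–O cleavage; the acetic acid buffer prevents base-induced loss of the C3 ester (elimination to the benzofuran), and the C–O bond of the carbinol is not broken.

Step 13
Reactants: 19 (2R,3R)-5-[(1S)-1-hydroxyethyl]-2-(prop-1-en-2-yl)-2,3-dihydro-1-benzofuran-3-yl 3-methylbutanoate
Product: 20 (1S)-1-[(2R,3R)-3-(3-methylbutanoyloxy)-2-(prop-1-en-2-yl)-2,3-dihydro-1-benzofuran-5-yl]ethyl 3-methylbut-2-enoate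
Conditions: 3-methylbut-2-enoyl chloride, pyridine, DMAP (cat.), CH2Cl2, 0 °C
Reagents that add atoms: 3-methylbut-2-enoyl chloride, CC(C)=CC(Cl)=O
Why: O-acylation of the benzylic alcohol with retention; pyridine instead of a trialkylamine avoids vinylketene formation and deconjugation of the senecioyl group.

Step 14
Reactants: 20 (1S)-1-[(2R,3R)-3-(3-methylbutanoyloxy)-2-(prop-1-en-2-yl)-2,3-dihydro-1-benzofuran-5-yl]ethyl 3-methylbut-2-enoate
Product: 22 (1S)-1-[(2R,3R)-3-(3-methylbutanoyloxy)-2-(3-oxoprop-1-en-2-yl)-2,3-dihydro-1-benzofuran-5-yl]ethyl 3-methylbut-2-enoate, via allylic alcohol 21 (not isolated)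
Conditions: SeO2 (1.5 equiv), 1,4-dioxane, 80 °C
Reagents that add atoms: selenium dioxide, O=[Se]=O
Why: Riley oxidation, in which an ene reaction of SeO2 at the CH3 of the electron-rich 1,1-disubstituted alkene and a [2,3]-sigmatropic shift give the allylic alcohol, which is oxidised on to the enal; the electron-poor senecioate alkene reacts more slowly and no stereocentre is touched.

**Compound list**

1 | (2S)-2-(acetyloxy)propanoyl chloride | C[C@H](OC(C)=O)C(Cl)=O | starting material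
2 | ethyl 3-iodopropanoate | CCOC(=O)CCI | starting material
3 | (3-ethoxy-3-oxopropyl)zinc iodide | CCOC(=O)CC[Zn]I | intermediate
4 | ethyl (5S)-5-(acetyloxy)-4-oxohexanoate | CCOC(=O)CCC(=O)[C@H](C)OC(C)=O | intermediate
5 | 6-[(1S)-1-hydroxyethyl]-4,5-dihydropyridazin-3(2H)-one | O=C1CCC(=NN1)[C@H](C)O | intermediate
6 | 6-[(1S)-1-(TBDPSO)ethyl]-4,5-dihydropyridazin-3(2H)-one | O=C1CCC(=NN1)[C@H](C)O[Si](c1ccccc1)(c1ccccc1)C(C)(C)C | intermediate
7 | 6-[(1S)-1-(TBDPSO)ethyl]pyridazin-3(2H)-one | O=c1ccc(n[nH]1)[C@H](C)O[Si](c1ccccc1)(c1ccccc1)C(C)(C)C | intermediate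
8 | 3-chloro-6-[(1S)-1-(TBDPSO)ethyl]pyridazine | Clc1ccc(nn1)[C@H](C)O[Si](c1ccccc1)(c1ccccc1)C(C)(C)C | intermediate
9 | dimethyl (4S,5S)-2,2-dimethyl-1,3-dioxolane-4,5-dicarboxylate (dimethyl 2,3-O-isopropylidene-D-tartrate) | COC(=O)[C@H]1OC(C)(C)O[C@@H]1C(=O)OC | starting material
10 | (4S,5S)-2,2-dimethyl-1,3-dioxolane-4,5-dicarbaldehyde | O=C[C@H]1OC(C)(C)O[C@@H]1C=O | intermediate
11 | (4R,5R)-4,5-diethynyl-2,2-dimethyl-1,3-dioxolane | C#C[C@H]1OC(C)(C)O[C@@H]1C#C | intermediate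
12 | (3R,4R)-hexa-1,5-diyne-3,4-diol | C#C[C@@H](O)[C@H](O)C#C | intermediate
13 | (3R,4R)-4-({6-[(1S)-1-(TBDPSO)ethyl]pyridazin-3-yl}oxy)hexa-1,5-diyn-3-ol | C#C[C@@H](Oc1ccc(nn1)[C@H](C)O[Si](c1ccccc1)(c1ccccc1)C(C)(C)C)[C@H](O)C#C | intermediate
14 | bridged [4+2] adduct of 13: a 2,3-diazabicyclo[2.2.2]octa-2,5,7-triene with the O–CH(C≡CH)–CH(OH) bridge from one bridgehead to the adjacent alkene carbon and the (1S)-1-(TBDPSO)ethyl group on the other bridgehead (bridgehead configuration depends on the face attacked and is lost with N2) | C#C[C@H]1OC23C=CC(N=N2)(C=C3[C@H]1O)[C@H](C)O[Si](c1ccccc1)(c1ccccc1)C(C)(C)C | intermediate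
15 | (2R,3R)-2-ethynyl-5-[(1S)-1-(TBDPSO)ethyl]-2,3-dihydro-1-benzofuran-3-ol | C#C[C@H]1Oc2ccc(cc2[C@H]1O)[C@H](C)O[Si](c1ccccc1)(c1ccccc1)C(C)(C)C | intermediate
16 | dimethylaluminium 3-alkoxide of the (E)-2-methylalkenyl(dimethyl)alane from 15 (Me on the internal, AlMe2 on the terminal alkene carbon) | C[Al](C)/C=C(\C)[C@H]1Oc2ccc(cc2[C@H]1O[Al](C)C)[C@H](C)O[Si](c1ccccc1)(c1ccccc1)C(C)(C)C | intermediate
17 | (2R,3R)-2-(prop-1-en-2-yl)-5-[(1S)-1-(TBDPSO)ethyl]-2,3-dihydro-1-benzofuran-3-ol | C=C(C)[C@H]1Oc2ccc(cc2[C@H]1O)[C@H](C)O[Si](c1ccccc1)(c1ccccc1)C(C)(C)C | intermediate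
18 | (2R,3R)-2-(prop-1-en-2-yl)-5-[(1S)-1-(TBDPSO)ethyl]-2,3-dihydro-1-benzofuran-3-yl 3-methylbutanoate | C=C(C)[C@H]1Oc2ccc(cc2[C@H]1OC(=O)CC(C)C)[C@H](C)O[Si](c1ccccc1)(c1ccccc1)C(C)(C)C | intermediate
19 | (2R,3R)-5-[(1S)-1-hydroxyethyl]-2-(prop-1-en-2-yl)-2,3-dihydro-1-benzofuran-3-yl 3-methylbutanoate | C=C(C)[C@H]1Oc2ccc(cc2[C@H]1OC(=O)CC(C)C)[C@H](C)O | intermediate
20 | (1S)-1-[(2R,3R)-3-(3-methylbutanoyloxy)-2-(prop-1-en-2-yl)-2,3-dihydro-1-benzofuran-5-yl]ethyl 3-methylbut-2-enoate | C=C(C)[C@H]1Oc2ccc(cc2[C@H]1OC(=O)CC(C)C)[C@H](C)OC(=O)C=C(C)C | intermediate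
21 | (1S)-1-[(2R,3R)-2-(3-hydroxyprop-1-en-2-yl)-3-(3-methylbutanoyloxy)-2,3-dihydro-1-benzofuran-5-yl]ethyl 3-methylbut-2-enoate | C=C(CO)[C@H]1Oc2ccc(cc2[C@H]1OC(=O)CC(C)C)[C@H](C)OC(=O)C=C(C)C | intermediate
22 | (1S)-1-[(2R,3R)-3-(3-methylbutanoyloxy)-2-(3-oxoprop-1-en-2-yl)-2,3-dihydro-1-benzofuran-5-yl]ethyl 3-methylbut-2-enoate (CNP0325942.1) | C=C(C=O)[C@H]1Oc2ccc([C@H](C)OC(=O)C=C(C)C)cc2[C@H]1OC(=O)CC(C)C | target

**Step count and risks**

Total steps: 14. Longest linear sequence: 12 (steps 1–5 and 8–14; steps 6–7 are the side branch).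

The three steps most likely to fail, in route order:

Step 4. The dehydrogenation runs hot and acidic next to the lactate-derived centre (α to C=N) and on a silyl ether, so loss of ee or of the TBDPS group is possible. Fallback: set out from 1 and build the diazine directly at the aromatic oxidation level. Zinc insertion into ethyl (Z)-3-iodoacrylate gives ethyl (2Z)-3-(iodozincio)prop-2-enoate F1. Pd-catalysed acylation with 1 (as in step 1) gives ethyl (2Z,5S)-5-(acetyloxy)-4-oxohex-2-enoate F2. Hydrazine hydrate in EtOH condenses with the cis-keto ester, with loss of the acetate, to 6-[(1S)-1-hydroxyethyl]pyridazin-3(2H)-one F3. TBDPSCl/imidazole then returns to the route at 7, with no oxidation step.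

Step 9. The 3-alkoxy-6-alkyl-diazine is an electron-rich azadiene and needs about 230 °C. At that temperature the free propargylic alcohol and the propargyl heteroaryl ether (O→N [3,3] shift) can compete with the cycloaddition. Fallback: set out from 13 and run the cycloaddition on the capped tether. TESCl/imidazole gives 3-{[(3R,4R)-4-(triethylsilyloxy)hexa-1,5-diyn-3-yl]oxy}-6-[(1S)-1-(TBDPSO)ethyl]pyridazine F4. Thermolysis in triisopropylbenzene passes through the bridged diazabicyclooctatriene adduct F5 to (2R,3R)-2-ethynyl-3-(triethylsilyloxy)-5-[(1S)-1-(TBDPSO)ethyl]-2,3-dihydro-1-benzofuran F6. PPTS in MeOH removes only the TES group and returns to the route at 15.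

Step 14. SeO2 must select the isopropenyl CH3 over the allylic C2–H, the senecioate methyls and the benzylic positions, and must not over-oxidise the acid-sensitive diester. Fallback: set out from 20 and replace selenium by a photooxygenation. The Schenck ene reaction with singlet oxygen (O2, tetraphenylporphyrin, hν, CH2Cl2, 0 °C) gives (1S)-1-[(2R,3R)-2-(3-hydroperoxyprop-1-en-2-yl)-3-(3-methylbutanoyloxy)-2,3-dihydro-1-benzofuran-5-yl]ethyl 3-methylbut-2-enoate F7. Dehydration of the primary allylic hydroperoxide with Ac2O/pyridine gives the enal and returns to the route at 22.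

**Further compounds**

F1 | step 4 | ethyl (2Z)-3-(iodozincio)prop-2-enoate | CCOC(=O)/C=C\[Zn]I
F2 | step 4 | ethyl (2Z,5S)-5-(acetyloxy)-4-oxohex-2-enoate | CCOC(=O)/C=C\C(=O)[C@H](C)OC(C)=O
F3 | step 4 | 6-[(1S)-1-hydroxyethyl]pyridazin-3(2H)-one | O=c1ccc(n[nH]1)[C@H](C)O
F4 | step 9 | 3-{[(3R,4R)-4-(triethylsilyloxy)hexa-1,5-diyn-3-yl]oxy}-6-[(1S)-1-(TBDPSO)ethyl]pyridazine | C#C[C@@H](Oc1ccc(nn1)[C@H](C)O[Si](c1ccccc1)(c1ccccc1)C(C)(C)C)[C@H](O[Si](CC)(CC)CC)C#C
F5 | step 9 | bridged diazabicyclo[2.2.2]octatriene adduct of F4 (triethylsilyl ether of 14) | C#C[C@H]1OC23C=CC(N=N2)(C=C3[C@H]1O[Si](CC)(CC)CC)[C@H](C)O[Si](c1ccccc1)(c1ccccc1)C(C)(C)C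
F6 | step 9 | (2R,3R)-2-ethynyl-3-(triethylsilyloxy)-5-[(1S)-1-(TBDPSO)ethyl]-2,3-dihydro-1-benzofuran | C#C[C@H]1Oc2ccc(cc2[C@H]1O[Si](CC)(CC)CC)[C@H](C)O[Si](c1ccccc1)(c1ccccc1)C(C)(C)C
F7 | step 14 | (1S)-1-[(2R,3R)-2-(3-hydroperoxyprop-1-en-2-yl)-3-(3-methylbutanoyloxy)-2,3-dihydro-1-benzofuran-5-yl]ethyl 3-methylbut-2-enoate | C=C(COO)[C@H]1Oc2ccc(cc2[C@H]1OC(=O)CC(C)C)[C@H](C)OC(=O)C=C(C)C
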